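You ask what part of the electrophile has reacted after 25 s in amber and in green, and your hunch is that the two can hardly differ, since green too holds twice the electrophile's charge in nucleophile.

- amber: electrophile 0.79 M; nucleophile 2.10 M; gas 200 mM (held); time 25 s
- green: electrophile 0.79 M; nucleophile 1.60 M; gas 200 mM (held); time 25 s

    electrophile + nucleophile → acid set free + target (k1 = 0.021 L mol⁻¹ s⁻¹)
    nucleophile + acid set free ⇌ protonated nucleophile, settled at all times (K2 = 29 L mol⁻¹)
    acid set free + free base ⇌ salt of the base, settled at all times (K3 = 650 L mol⁻¹)
    nucleophile + target ⇌ idle adduct, settled at all times (K4 = 0.69 L mol⁻¹)
    gas ⇌ free base, rate k5*(csat - [free base]) (k5 = 0.31 s⁻¹, csat = 200 mM)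
    acid set free → by-product carried off (k6 = 0.014 s⁻¹)

- for target the idle adduct is counted in
- at the start none of free base is dissolved
- run time (amber): 25 s

1. part of the electrophile that has reacted at the end, amber
2. part of the electrophile that has reacted at the end, green
3. what raising the concentration of nucleophile from its lowest to its highest value here does to the part of the electrophile that has reacted (changes below 5 percentage points count as none) (no change / it rises / it falls)

I would not count by the charge, because one reacted electrophile costs more than one nucleophile. I take free base at 200 mM from the start, because the gas crosses with a half-time of 2.24 s, shorter than green's 21 s half-life of the electrophile by step 1 alone. I drop step 6, because it acts on free acid set free, which with amber's charged nucleophile and free base at 200 mM is a share of 0.521% of the acid present, so its 50 s half-life stretches to 9500 s for the acid as a whole, longer than the run. At its charged amount, amber's nucleophile then holds 59.2% of any target as idle adduct and takes 31.9% of any acid set free. Adding these to the one nucleophile of the reaction gives 1.91 for amber and 1.79 for green: this is the price, the nucleophile withdrawn per electrophile reacted.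

The charged nucleophile minus the price times the charged electrophile leaves a surplus of 0.591 M in amber and 0.188 M in green, so on this reckoning the electrophile stays the limiting reagent in both, with less to spare in green. With the nucleophile falling in step with the electrophile, the rate integrates in closed form: the fraction of electrophile left is the surplus divided by (nucleophile charged × exp(k1 × surplus × time) − price × electrophile charged). I commit to 56.4% for amber and 46.9% for green, a rise of 9.5 percentage points, which is more than the 5 points that counts, so against your hunch the flasks differ.

The forecast gives 58% (from 52% to 63%) for amber and 48% (from 42% to 53%) for green, says it rises, and describes the run as going “roughly as a slowed second-order reaction”; its figures stand a little above mine.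

The simulation gives 56.9% for amber and 47.4% for green, so it rises by 9.5 points, inside the forecast's ranges and near my figures. Amber's state at 25.0 s gives a read price of 1.73 against the 1.91 reckoned from the charge. Read at 1.5 min, the same amber flask gets the same reckoning, with the price and surplus from the charge held unchanged, and the closed form gives 88.0% reacted; the flask stands at 90.3%, with 46% of its nucleophile still unbound, which gives a read price of 1.58.

All constants are those of an exercise; the result is computed.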